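## Retrosynthetic overview

1. The target acid comes from methyl ester 22 by saponification; 22 comes from a Sonogashira union of the alkyne-armed dioxane 17 with the (E)-iodoalkene 21.
2. The only ring, the 1,2-dioxane, is not closed as a six-membered ring. Its four carbons C3–C6 are carried as a cyclobutanol (13), and O1–O2 enters as one molecule of O2 inserted into the bond between the carbinol carbon (future C6) and its more substituted neighbour (future C3); methanol then converts the hemiketal into the ketal, three components in one flask.
3. The feature that allows this: C6 is a peroxyketal, a masked ketone, standing 1,4 to the peroxy-bearing methine C3 across the C4–C5 bridge. That is the pattern left by β-scission of a 1,2-disubstituted cyclobutanol, and the axial OMe with both carbon chains equatorial is the thermodynamic arrangement.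
4. Absolute configuration: lipase kinetic resolution of the racemic core ester 16 directly after the ring expansion.
5. Rings in order: cyclobutane (bought as cyclobutanone, armed by aza-enolate alkylation and Grignard addition), then a temporary cis-fused γ-lactone 11 (opened again), then the 1,2-dioxane. Fragment 21 comes from dec-9-en-1-ol by Wacker oxidation, alcohol oxidation and Takai olefination.

Key step: step 5

Numbering used for the dioxane: O1, O2, C3 (methine bearing the acetic acid arm), C4, C5, C6 (ketal carbon).

Assumption: the sense of enantiopreference of a lipase for a stereocentre β to the acyl carbon cannot be predicted; the route is written for an enzyme that hydrolyses the (3R,6S)-ester faster, so that the (3S,6R)-ester is recovered.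

## Route

Step 1
Reactants: 1 cyclobutanone; 2 cyclohexylamine
Product: 3 N-cyclohexylcyclobutanimine
Conditions: 4 Å molecular sieves, Et2O, rt
Reagents that add atoms: none
Why: Imine condensation driven by removal of water gives the N-cyclohexyl imine, the usual handle for clean α-monoalkylation of cyclobutanone, whose own enolate self-condenses.

Step 2
Reactants: 3 N-cyclohexylcyclobutanimine; 4 methyl bromoacetate
Product: 7 racemic methyl 2-(2-oxocyclobutyl)acetate, via lithium azaenolate 5 (not isolated), via alkylated imine 6 (not isolated)
Conditions: LDA, THF, −78 to 0 °C; 4, −78 °C to rt; then aq. oxalic acid, rt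
Reagents that add atoms: water, O
Why: Metalloenamine (aza-enolate) alkylation installs the two-carbon acid arm by SN2 displacement of bromide, and mild aqueous acid hydrolyses the imine; the new stereocentre is racemic and is erased in step 5.

Step 3
Reactants: 7 racemic methyl 2-(2-oxocyclobutyl)acetate; 8 (5-chloropent-1-yn-1-yl)trimethylsilane
Product: 11 racemic cis-fused 1-[5-(trimethylsilyl)pent-4-yn-1-yl]-2-oxabicyclo[3.2.0]heptan-3-one, via Grignard reagent 9 (not isolated), via chloromagnesium alkoxide 10 (not isolated)
Conditions: 8, Mg, THF, reflux; then 7, LaCl3·2LiCl (cat.), THF, −78 °C to rt; aq. NH4Cl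
Reagents that add atoms: none
Why: Grignard 1,2-addition is chemoselective for the strained ketone over the ester at −78 °C, attack anti to the C2 arm places the alkoxide cis to the ester, and this lactonises on warming, so the γ-lactone serves as a stable temporary ring (any epimer that cannot lactonise is carried along, since step 4 gives the same hydroxy ester and step 5 erases both stereocentres).

Step 4
Reactants: 11 racemic cis-fused lactone
Product: 13 methyl 2-[2-hydroxy-2-(pent-4-yn-1-yl)cyclobutyl]acetate (racemic, mainly OH cis to the ester arm), via potassium carboxylate 12 (not isolated)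
Conditions: KOH (1.5 equiv), MeOH/H2O, rt; CO2 to pH 8, evaporation; MeI, DMF, rt
Reagents that add atoms: potassium hydroxide, [K+].[OH-]; iodomethane, CI
Why: Saponification of the lactone and base-mediated protodesilylation of the alkynylsilane occur together, and SN2 O-methylation of the potassium carboxylate gives the γ-hydroxy methyl ester without passing through the free hydroxy acid or acidic conditions that would close the lactone again.

Step 5
Reactants: 13 methyl 2-[2-hydroxy-2-(pent-4-yn-1-yl)cyclobutyl]acetate
Product: 16 racemic methyl 2-[(3S*,6R*)-6-methoxy-6-(pent-4-yn-1-yl)-1,2-dioxan-3-yl]acetate, via hydroperoxy ketone 14 (not isolated), via dioxanol 15 (not isolated)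
Conditions: Co(acac)2 (20 mol %), O2 (1 atm), ClCH2CH2Cl, rt to 40 °C; then argon, MeOH, TsOH·H2O (0.6 equiv), rt, same flask
Reagents that add atoms: dioxygen, O=O; methanol, CO
Why: The trivalent cobalt–peroxo species formed from Co(acac)2 and O2 exchanges with the tertiary alcohol and releases the cyclobutyloxy radical, whose strain-driven β-scission cuts the ring bond to the more substituted carbon; the secondary alkyl radical captures O2 and the peroxyl radical is reduced by divalent cobalt to γ-hydroperoxy ketone 14, so that O2 is in effect inserted into the C–C(OH) bond. The closest known reaction type is the Co(acac)2/O2 oxidative ring expansion of cyclobutanols (tertiary ones included) to 1,2-dioxan-3-ols, followed by the standard acid-catalysed exchange of a peroxy hemiketal into its methyl ketal. The 1,2-dioxane closes by 6-exo-trig addition of the hydroperoxide oxygen to the ketone carbonyl (14 to 15), the four-membered carbocycle thus growing by the two oxygen atoms. C3 is created when O2 meets a planar radical and is therefore racemic (resolved in step 6), whereas C6 is set relative to it through the peroxycarbenium ion in TsOH/MeOH: axial attack of methanol and the anomeric effect both hold OMe axial while the two carbon chains stay equatorial, which is the (3S*,6R*) relationship of the target. The step needs regioselective β-scission, secured by the secondary versus primary radical (the exocyclic chain is not cleaved because that releases no strain), and it needs ring opening to outrun lactonisation of the γ-hydroxy ester and any radical attack on the terminal alkyne, for which the neutral medium, the mild temperature and the fast O2 capture are relied upon.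

Step 6
Reactants: 16 racemic methyl 2-[(3S*,6R*)-6-methoxy-6-(pent-4-yn-1-yl)-1,2-dioxan-3-yl]acetate
Product: 17 methyl 2-[(3S,6R)-6-methoxy-6-(pent-4-yn-1-yl)-1,2-dioxan-3-yl]acetate (recovered, unreacted enantiomer)
Conditions: lipase chosen from a panel to leave 17 unreacted, phosphate buffer pH 7.0/MTBE, 30 °C, run to about 55% conversion (pH-stat); extraction at pH 8
Reagents that add atoms: none
Why: Lipase-catalysed enantioselective ester hydrolysis (kinetic resolution) removes the fast-reacting enantiomer as its water-soluble carboxylate, and running past half conversion raises the ee of the recovered ester, which fixes the absolute configuration at C3 and with it at C6, while neutral pH leaves peroxide and ketal intact.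

Step 7
Reactants: 18 dec-9-en-1-ol
Product: 19 10-hydroxydecan-2-one
Conditions: PdCl2 (10 mol %), CuCl (co-catalyst), O2 (1 atm), DMF/H2O, rt
Reagents that add atoms: water, O
Why: Tsuji–Wacker oxidation, in which Markovnikov hydroxypalladation of the terminal alkene by divalent palladium and β-hydride elimination give the methyl ketone and copper chloride with O2 turns the catalyst over, tolerates the remote primary alcohol.

Step 8
Reactants: 19 10-hydroxydecan-2-one
Product: 20 9-oxodecanal
Conditions: TEMPO (10 mol %), PhI(OAc)2, CH2Cl2, rt
Reagents that add atoms: none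
Why: Oxoammonium (TEMPO/PhI(OAc)2) oxidation of the primary alcohol stops at the aldehyde and leaves the ketone untouched.

Step 9
Reactants: 20 9-oxodecanal
Product: 21 (E)-11-iodoundec-10-en-2-one
Conditions: CrCl2, CHI3, THF/1,4-dioxane, 0 °C to rt
Reagents that add atoms: iodoform, IC(I)I
Why: Takai olefination, in which the geminal dichromium reagent from CHI3 and CrCl2 adds to the aldehyde much faster than to the methyl ketone and anti elimination gives the (E)-iodoalkene preferentially.

Step 10
Reactants: 17 methyl 2-[(3S,6R)-6-methoxy-6-(pent-4-yn-1-yl)-1,2-dioxan-3-yl]acetate; 21 (E)-11-iodoundec-10-en-2-one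
Product: 22 methyl 2-[(3S,6R)-6-methoxy-6-[(6E)-15-oxohexadec-6-en-4-yn-1-yl]-1,2-dioxan-3-yl]acetate
Conditions: PdCl2(PPh3)2 (5 mol %), CuI (10 mol %), Et3N, THF, rt, degassed
Reagents that add atoms: none
Why: Sonogashira coupling of the terminal alkyne with the (E)-alkenyl iodide proceeds at room temperature with retention of alkene geometry, conditions under which dialkyl peroxyketals of this kind should persist, and no stereocentre is touched.

Step 11
Reactants: 22 methyl 2-[(3S,6R)-6-methoxy-6-[(6E)-15-oxohexadec-6-en-4-yn-1-yl]-1,2-dioxan-3-yl]acetate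
Product: 24 2-[(3S,6R)-6-methoxy-6-[(6E)-15-oxohexadec-6-en-4-yn-1-yl]-1,2-dioxan-3-yl]acetic acid, via lithium carboxylate 23 (not isolated)
Conditions: LiOH·H2O, THF/H2O, 0 °C; then cold 0.5 M HCl to pH 3–4
Reagents that add atoms: lithium hydroxide, [Li+].[OH-]
Why: Saponification of the unhindered methyl ester at 0 °C should be far faster than α-deprotonation, so β-elimination of the peroxide and epimerisation at C3 are not expected, the carboxylate formed is inert to it, and the ketal sees only base and a brief cold dilute acid.

## Compound list

1 | cyclobutanone | O=C1CCC1 | starting material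
2 | cyclohexylamine | NC1CCCCC1 | starting material
3 | N-cyclohexylcyclobutanimine | C1CC(=NC2CCCCC2)C1 | intermediate
4 | methyl bromoacetate | COC(=O)CBr | starting material
5 | lithium azaenolate of 3 (N-lithio-N-cyclohexylcyclobut-1-en-1-amine) | [Li]N(C1CCCCC1)C1=CCC1 | intermediate (not isolated)
6 | methyl 2-[2-(cyclohexylimino)cyclobutyl]acetate (racemic) | COC(=O)CC1CCC1=NC1CCCCC1 | intermediate (not isolated)
7 | methyl 2-(2-oxocyclobutyl)acetate (racemic) | COC(=O)CC1CCC1=O | intermediate
8 | (5-chloropent-1-yn-1-yl)trimethylsilane | C[Si](C)(C)C#CCCCCl | starting material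
9 | [5-(trimethylsilyl)pent-4-yn-1-yl]magnesium chloride | C[Si](C)(C)C#CCCC[Mg]Cl | intermediate (not isolated)
10 | chloromagnesium alkoxide of methyl 2-[2-hydroxy-2-[5-(trimethylsilyl)pent-4-yn-1-yl]cyclobutyl]acetate (racemic) | COC(=O)CC1CCC1(O[Mg]Cl)CCCC#C[Si](C)(C)C | intermediate (not isolated)
11 | cis-fused 1-[5-(trimethylsilyl)pent-4-yn-1-yl]-2-oxabicyclo[3.2.0]heptan-3-one (racemic, both enantiomers written) | O=C1C[C@H]2CC[C@@]2(CCCC#C[Si](C)(C)C)O1.O=C1C[C@@H]2CC[C@]2(CCCC#C[Si](C)(C)C)O1 | intermediate
12 | potassium 2-[2-hydroxy-2-(pent-4-yn-1-yl)cyclobutyl]acetate (racemic) | [K+].[O-]C(=O)CC1CCC1(O)CCCC#C | intermediate (not isolated)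
13 | methyl 2-[2-hydroxy-2-(pent-4-yn-1-yl)cyclobutyl]acetate (racemic, diastereomer mixture, mainly OH cis to the ester arm) | COC(=O)CC1CCC1(O)CCCC#C | intermediate
14 | methyl 3-hydroperoxy-6-oxoundec-10-ynoate (racemic) | COC(=O)CC(OO)CCC(=O)CCCC#C | intermediate (not isolated)
15 | methyl 2-[6-hydroxy-6-(pent-4-yn-1-yl)-1,2-dioxan-3-yl]acetate (racemic, anomer mixture) | COC(=O)CC1CCC(O)(CCCC#C)OO1 | intermediate (not isolated)
16 | methyl 2-[(3S*,6R*)-6-methoxy-6-(pent-4-yn-1-yl)-1,2-dioxan-3-yl]acetate (racemic, both enantiomers written) | CO[C@@]1(CCCC#C)CC[C@@H](CC(=O)OC)OO1.CO[C@]1(CCCC#C)CC[C@H](CC(=O)OC)OO1 | intermediate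
17 | methyl 2-[(3S,6R)-6-methoxy-6-(pent-4-yn-1-yl)-1,2-dioxan-3-yl]acetate | CO[C@@]1(CCCC#C)CC[C@@H](CC(=O)OC)OO1 | intermediate
18 | dec-9-en-1-ol | C=CCCCCCCCCO | starting material
19 | 10-hydroxydecan-2-one | CC(=O)CCCCCCCCO | intermediate
20 | 9-oxodecanal | CC(=O)CCCCCCCC=O | intermediate
21 | (E)-11-iodoundec-10-en-2-one | CC(=O)CCCCCCC/C=C/I | intermediate
22 | methyl 2-[(3S,6R)-6-methoxy-6-[(6E)-15-oxohexadec-6-en-4-yn-1-yl]-1,2-dioxan-3-yl]acetate | CO[C@@]1(CCCC#C/C=C/CCCCCCCC(C)=O)CC[C@@H](CC(=O)OC)OO1 | intermediate
23 | lithium 2-[(3S,6R)-6-methoxy-6-[(6E)-15-oxohexadec-6-en-4-yn-1-yl]-1,2-dioxan-3-yl]acetate | [Li+].CO[C@@]1(CCCC#C/C=C/CCCCCCCC(C)=O)CC[C@@H](CC(=O)[O-])OO1 | intermediate (not isolated)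
24 | 2-[(3S,6R)-6-methoxy-6-[(6E)-15-oxohexadec-6-en-4-yn-1-yl]-1,2-dioxan-3-yl]acetic acid | CO[C@@]1(CCCC#C/C=C/CCCCCCCC(C)=O)CC[C@@H](CC(=O)O)OO1 | target

## Step count and risks

Total step count: 11. Longest linear sequence: 8 steps (steps 1–6, 10, 11).

Steps most likely to fail:

Step 5. What may go wrong: closure of the cis-γ-hydroxy ester to the lactone before or at the cobalt alkoxide stage, cobalt-induced breakdown of the hydroperoxide once formed, and incomplete regioselectivity of β-scission. The fallback sets out from Grignard reagent 9 (made from 8 as in step 3) and comes back at 16; it builds the peroxide by hydroperoxyketal conjugate addition instead of O2 insertion. Reagent 9 is added to N-methoxy-N-methylpent-4-enamide (THF, 0 °C) to give 10-(trimethylsilyl)dec-1-en-9-yn-5-one F1. Cross-metathesis of F1 with methyl acrylate (second-generation Hoveyda–Grubbs catalyst, CH2Cl2, 40 °C) gives methyl (2E)-6-oxo-11-(trimethylsilyl)undec-2-en-10-ynoate F2. Urea–hydrogen peroxide with Sc(OTf)3 (cat.) in MeOH converts the ketone into methyl (2E)-6-hydroperoxy-6-methoxy-11-(trimethylsilyl)undec-2-en-10-ynoate F3. Et2NH in CF3CH2OH closes the ring by intramolecular peroxy-Michael addition, and TsOH/MeOH equilibrates the ketal to racemic methyl 2-[(3S*,6R*)-6-methoxy-6-[5-(trimethylsilyl)pent-4-yn-1-yl]-1,2-dioxan-3-yl]acetate F4. TBAF buffered with AcOH (THF, 0 °C) removes the silyl group and gives 16.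

Step 6. What may go wrong: too low an enantioselectivity of the hydrolase for a stereocentre β to the acyl group. The fallback sets out from 16 and comes back at 17: the enantiomers of 16 are separated by preparative chromatography on a chiral stationary phase (amylose tris(3,5-dimethylphenylcarbamate), supercritical CO2/MeOH), and the (3S,6R)-enantiomer is assigned by correlation with the target acid. No new compound is made.

Step 10. What may go wrong: reduction of the O–O bond by triphenylphosphine or zerovalent palladium, and copper-mediated homocoupling of the alkyne. The fallback sets out from 13 and 21 and comes back at 22; it moves the coupling ahead of the oxygenation so that no peroxide meets the metals. Cyclobutanol 13 and 21 (PdCl2(PPh3)2, CuI, Et3N, THF) give methyl 2-[2-hydroxy-2-[(6E)-15-oxohexadec-6-en-4-yn-1-yl]cyclobutyl]acetate F5. The conditions of step 5 then give racemic methyl 2-[(3S*,6R*)-6-methoxy-6-[(6E)-15-oxohexadec-6-en-4-yn-1-yl]-1,2-dioxan-3-yl]acetate F6. The lipase resolution of step 6, applied to F6 with the enzyme chosen for that ester, leaves 22.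

Further compounds
F1 | step 5 | 10-(trimethylsilyl)dec-1-en-9-yn-5-one | C=CCCC(=O)CCCC#C[Si](C)(C)C
F2 | step 5 | methyl (2E)-6-oxo-11-(trimethylsilyl)undec-2-en-10-ynoate | COC(=O)/C=C/CCC(=O)CCCC#C[Si](C)(C)C
F3 | step 5 | methyl (2E)-6-hydroperoxy-6-methoxy-11-(trimethylsilyl)undec-2-en-10-ynoate (racemic) | COC(=O)/C=C/CCC(OC)(OO)CCCC#C[Si](C)(C)C
F4 | step 5 | methyl 2-[(3S*,6R*)-6-methoxy-6-[5-(trimethylsilyl)pent-4-yn-1-yl]-1,2-dioxan-3-yl]acetate (racemic, both enantiomers written) | CO[C@@]1(CCCC#C[Si](C)(C)C)CC[C@@H](CC(=O)OC)OO1.CO[C@]1(CCCC#C[Si](C)(C)C)CC[C@H](CC(=O)OC)OO1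
F0 | step 6 | none | none
F5 | step 10 | methyl 2-[2-hydroxy-2-[(6E)-15-oxohexadec-6-en-4-yn-1-yl]cyclobutyl]acetate (racemic, diastereomer mixture) | COC(=O)CC1CCC1(O)CCCC#C/C=C/CCCCCCCC(C)=O
F6 | step 10 | methyl 2-[(3S*,6R*)-6-methoxy-6-[(6E)-15-oxohexadec-6-en-4-yn-1-yl]-1,2-dioxan-3-yl]acetate (racemic, both enantiomers written) | CO[C@@]1(CCCC#C/C=C/CCCCCCCC(C)=O)CC[C@@H](CC(=O)OC)OO1.CO[C@]1(CCCC#C/C=C/CCCCCCCC(C)=O)CC[C@H](CC(=O)OC)OO1
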